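## Retrosynthetic overview

1. Target ⇐ (2S)-tetra-MOM flavanone; the four MOM ethers are removed with acid in the last step.
2. Key disconnection C2–C1′: chromone C2 is made nucleophilic as a nickel homoenolate (η3-4-silyloxychromenyl nickel) and joined to a ring B aryl bromide under chiral-ligand control. Two normally electrophilic carbons are coupled and C2 (S) is set in this step.
3. Chromone ⇐ 2-hydroxy-4,6-bis(MOM)-3,5-diprenylacetophenone plus one carbon from DMF-DMA (enaminone cyclisation) ⇐ phloroacetophenone + prenyl bromide.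
4. Aryl bromide ⇐ 4-bromoresorcinol by MOM protection, lithiation between the two oxygens and prenylation.
5. Ring order: ring A is bought, ring C is closed before the key step, ring B is bought and attached last.

Assumption: the facial sense of the chiral ligand in step 6 cannot be predicted for this new coupling. (S,S)-iPr-BiOX, i.e. (4S,4′S)-4,4′-di(propan-2-yl)-4,4′,5,5′-tetrahydro-2,2′-bi-1,3-oxazole, is written; if it gives the 2R product, the equally available (R,R) ligand is used. The check is chiral HPLC on 15 and CD of 16 (2S: positive band near 330 nm, negative near 290 nm).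

## Route

Step 1
Reactants: 1 2,4,6-trihydroxyacetophenone; 2 prenyl bromide (1-bromo-3-methylbut-2-ene)
Product: 3 1-[2,4,6-trihydroxy-3,5-bis(3-methylbut-2-en-1-yl)phenyl]ethan-1-one
Conditions: 2 (2.2 equiv), 10% aq. KOH, 0 °C to rt, 4 h; acidify; chromatography
Reagents that add atoms: prenyl bromide (2), CC(C)=CCBr
Why: The polyphenoxide of 1 reacts as a vinylogous enolate and is C-alkylated by the soft allylic bromide at both free ring carbons (direct nuclear C-prenylation), giving the 3,5-diprenyl compound in modest yield (about 30%) from cheap materials after separation from mono- and over-alkylated products.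

Step 2
Reactants: 3 1-[2,4,6-trihydroxy-3,5-bis(3-methylbut-2-en-1-yl)phenyl]ethan-1-one; 4 chloromethyl methyl ether
Product: 5 1-[2-hydroxy-4,6-bis(methoxymethoxy)-3,5-bis(3-methylbut-2-en-1-yl)phenyl]ethan-1-one
Conditions: 4 (2.3 equiv), K2CO3, acetone, 0 °C to 40 °C
Reagents that add atoms: chloromethyl methyl ether (4), COCCl
Why: MOM protection (Williamson-type O-alkylation) takes the para hydroxyl and one ortho hydroxyl, while the last ortho hydroxyl is held in a strong hydrogen bond to the acetyl group and stays free for the later ring closure.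

Step 3
Reactants: 5 1-[2-hydroxy-4,6-bis(methoxymethoxy)-3,5-bis(3-methylbut-2-en-1-yl)phenyl]ethan-1-one; 6 N,N-dimethylformamide dimethyl acetal
Product: 8 5,7-bis(methoxymethoxy)-6,8-bis(3-methylbut-2-en-1-yl)-4H-chromen-4-one, via enaminone 7 (not isolated)
Conditions: 6 (3 equiv), toluene, 95 °C, 3 h; evaporate; AcOH, CH2Cl2, 40 °C
Reagents that add atoms: N,N-dimethylformamide dimethyl acetal (6), COC(OC)N(C)C
Why: Condensation of the methyl ketone with the amide acetal gives the enaminone, and weak acid triggers addition–elimination by the free phenol with loss of dimethylamine (enaminone route to chromones), closing ring C without cleaving aryl MOM ethers or cyclising prenyl groups.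

Step 4
Reactants: 9 4-bromobenzene-1,3-diol (4-bromoresorcinol); 4 chloromethyl methyl ether
Product: 10 1-bromo-2,4-bis(methoxymethoxy)benzene
Conditions: 4 (2.5 equiv), K2CO3, acetone, 0 °C to rt
Reagents that add atoms: chloromethyl methyl ether (4), COCCl
Why: Standard MOM protection of both phenols, which also installs two ortho-directing groups flanking C3.

Step 5
Reactants: 10 1-bromo-2,4-bis(methoxymethoxy)benzene; 2 prenyl bromide
Product: 12 1-bromo-2,4-bis(methoxymethoxy)-3-(3-methylbut-2-en-1-yl)benzene, via aryllithium 11 (not isolated)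
Conditions: LiN(iPr)2 (1.15 equiv), THF, −78 °C, 1 h; then CuBr·SMe2 (10 mol %), 2 (1.3 equiv), −78 to 0 °C
Reagents that add atoms: prenyl bromide (2), CC(C)=CCBr
Why: Directed ortho-metalation removes the proton between the two MOM ethers (doubly activated and meta to bromine, so the amide base causes neither bromine–lithium exchange nor aryne formation), and copper-catalysed allylation of the aryllithium at the primary carbon of prenyl bromide gives the SN2 product.

Step 6
Reactants: 8 5,7-bis(methoxymethoxy)-6,8-bis(3-methylbut-2-en-1-yl)-4H-chromen-4-one; 12 1-bromo-2,4-bis(methoxymethoxy)-3-(3-methylbut-2-en-1-yl)benzene; 13 chlorotriethylsilane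
Product: 15 (2S)-2-[2,4-bis(methoxymethoxy)-3-(3-methylbut-2-en-1-yl)phenyl]-5,7-bis(methoxymethoxy)-6,8-bis(3-methylbut-2-en-1-yl)-2,3-dihydro-4H-chromen-4-one, via triethylsilyl enol ether 14 (not isolated)
Conditions: NiCl2(dme) (10 mol %), (S,S)-iPr-BiOX (12 mol %), Mn powder (3 equiv), Et3SiCl (2 equiv), 12 (1.5 equiv), DMA, 10 °C to rt, 24 h; then 1 M aq. HCl, THF, 0 °C, 15 min
Reagents that add atoms: 1-bromo-2,4-bis(methoxymethoxy)-3-(3-methylbut-2-en-1-yl)benzene (12), CC(C)=CCc1c(OCOC)ccc(Br)c1OCOC
Why: Proposed new method: zerovalent nickel (from NiCl2(dme) and Mn) adds oxidatively to chromone 8 as its carbonyl oxygen is silylated by Et3SiCl, giving an η3-(4-triethylsilyloxy-2H-chromen-2-yl)nickel species, a chromanone homoenolate that is nucleophilic at the normally electrophilic C2; after one-electron reduction by Mn it takes up aryl bromide 12, and inner-sphere reductive elimination from the aryl(allyl) trivalent nickel centre forms C2–C1′ at the less hindered oxygen-bearing allyl terminus, with the C2-symmetric bis(oxazoline) ligand deciding which face of the planar chromenyl ligand carries nickel and hence the aryl group (2S), and mild acid then hydrolyses the silyl enol ether to the ketone without touching C2; the closest known reaction types are the nickel-catalysed reductive conjugate arylation of enones with aryl halides and chlorosilanes through 1-silyloxyallylnickel intermediates, nickel-catalysed enantioselective arylation of η3-benzopyranyl electrophiles, and enantioselective nickel-catalysed reductive cross-electrophile couplings with bis(oxazoline) ligands.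

Step 7
Reactants: 15 (2S)-2-[2,4-bis(methoxymethoxy)-3-(3-methylbut-2-en-1-yl)phenyl]-5,7-bis(methoxymethoxy)-6,8-bis(3-methylbut-2-en-1-yl)-2,3-dihydro-4H-chromen-4-one
Product: 16 (2S)-2-[2,4-dihydroxy-3-(3-methylbut-2-en-1-yl)phenyl]-5,7-dihydroxy-6,8-bis(3-methylbut-2-en-1-yl)-2,3-dihydro-4H-chromen-4-one (CNP0129172.1)
Conditions: 3 M HCl in MeOH/THF (4:1), 40 °C, about 3 h (monitor); quench with NaHCO3 buffer to pH 6
Reagents that add atoms: none
Why: Acid-catalysed transacetalisation to methanol removes all four MOM ethers as dimethoxymethane (the usual MOM cleavage for prenylated flavanones); no base is present, so the base-labile C2 centre is not opened by retro-oxa-Michael reaction and stays S, and at 40 °C the prenyl groups should not cyclise appreciably onto the neighbouring phenols.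

## Compound list

1 | 2,4,6-trihydroxyacetophenone | CC(=O)c1c(O)cc(O)cc1O | starting material
2 | prenyl bromide (1-bromo-3-methylbut-2-ene) | CC(C)=CCBr | starting material
3 | 1-[2,4,6-trihydroxy-3,5-bis(3-methylbut-2-en-1-yl)phenyl]ethan-1-one | CC(=O)c1c(O)c(CC=C(C)C)c(O)c(CC=C(C)C)c1O | intermediate
4 | chloromethyl methyl ether | COCCl | starting material
5 | 1-[2-hydroxy-4,6-bis(methoxymethoxy)-3,5-bis(3-methylbut-2-en-1-yl)phenyl]ethan-1-one | CC(=O)c1c(O)c(CC=C(C)C)c(OCOC)c(CC=C(C)C)c1OCOC | intermediate
6 | N,N-dimethylformamide dimethyl acetal | COC(OC)N(C)C | starting material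
7 | (2E)-3-(dimethylamino)-1-[2-hydroxy-4,6-bis(methoxymethoxy)-3,5-bis(3-methylbut-2-en-1-yl)phenyl]prop-2-en-1-one | CN(C)/C=C/C(=O)c1c(O)c(CC=C(C)C)c(OCOC)c(CC=C(C)C)c1OCOC | intermediate
8 | 5,7-bis(methoxymethoxy)-6,8-bis(3-methylbut-2-en-1-yl)-4H-chromen-4-one | O=c1ccoc2c(CC=C(C)C)c(OCOC)c(CC=C(C)C)c(OCOC)c12 | intermediate
9 | 4-bromobenzene-1,3-diol | Oc1ccc(Br)c(O)c1 | starting material
10 | 1-bromo-2,4-bis(methoxymethoxy)benzene | COCOc1ccc(Br)c(OCOC)c1 | intermediate
11 | [3-bromo-2,6-bis(methoxymethoxy)phenyl]lithium | [Li]c1c(OCOC)ccc(Br)c1OCOC | intermediate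
12 | 1-bromo-2,4-bis(methoxymethoxy)-3-(3-methylbut-2-en-1-yl)benzene | CC(C)=CCc1c(OCOC)ccc(Br)c1OCOC | intermediate
13 | chlorotriethylsilane | CC[Si](Cl)(CC)CC | starting material
14 | triethyl{[(2S)-2-[2,4-bis(methoxymethoxy)-3-(3-methylbut-2-en-1-yl)phenyl]-5,7-bis(methoxymethoxy)-6,8-bis(3-methylbut-2-en-1-yl)-2H-chromen-4-yl]oxy}silane | CC(C)=CCc1c(OCOC)ccc([C@@H]2C=C(O[Si](CC)(CC)CC)c3c(OCOC)c(CC=C(C)C)c(OCOC)c(CC=C(C)C)c3O2)c1OCOC | intermediate
15 | (2S)-2-[2,4-bis(methoxymethoxy)-3-(3-methylbut-2-en-1-yl)phenyl]-5,7-bis(methoxymethoxy)-6,8-bis(3-methylbut-2-en-1-yl)-2,3-dihydro-4H-chromen-4-one | CC(C)=CCc1c(OCOC)ccc([C@@H]2CC(=O)c3c(OCOC)c(CC=C(C)C)c(OCOC)c(CC=C(C)C)c3O2)c1OCOC | intermediate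
16 | (2S)-2-[2,4-dihydroxy-3-(3-methylbut-2-en-1-yl)phenyl]-5,7-dihydroxy-6,8-bis(3-methylbut-2-en-1-yl)-2,3-dihydro-4H-chromen-4-one | CC(C)=CCc1c(O)ccc([C@@H]2CC(=O)c3c(O)c(CC=C(C)C)c(O)c(CC=C(C)C)c3O2)c1O | target

## Step count

Total step count: 7.
Longest linear sequence: 5 steps (steps 1, 2, 3, 6, 7); the ring B branch is steps 4 and 5.

## Steps most likely to fail, with fallbacks

**Step 6 (new enantioselective nickel coupling).** The risks are low conversion of the chromone, biaryl or hydrodehalogenation by-products from 12, and low ee. The fallback sets out from 12 (and uses 8) and comes back at 15. Bromine–lithium exchange on 12 (n-BuLi, THF, −78 °C) gives [2,4-bis(methoxymethoxy)-3-(3-methylbut-2-en-1-yl)phenyl]lithium F1. This is quenched with B(OMe)3 and worked up with aqueous NH4Cl to [2,4-bis(methoxymethoxy)-3-(3-methylbut-2-en-1-yl)phenyl]boronic acid F2. F2 is then added to chromone 8 in a rhodium-catalysed asymmetric 1,4-addition ([Rh(OH)(cod)]2 3 mol %, an electron-poor chiral bisphosphine of the MeO-F12-BIPHEP type in the enantiomer that gives 2S, toluene/H2O, rt, no added base), which gives ketone 15 directly. Here the aryl group is the nucleophile and the chromone the electrophile, and the base-free medium keeps C2 closed.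

**Step 7 (acidic removal of four MOM groups next to three prenyl groups and an acid- and base-sensitive C2).** The risks are chroman formation from prenyl groups and erosion of ee through ring opening assisted by the 2′,4′-dioxygenated ring B. The fallback sets out from 8 and 12 and comes back at 16; it moves the acid step in front of the stereocentre and changes the protecting groups for the endgame.
- 8 is methanolysed (HCl, MeOH, 40 °C) to 5,7-dihydroxy-6,8-bis(3-methylbut-2-en-1-yl)-4H-chromen-4-one F3, which is silylated (Et3SiCl, imidazole, DMF) to 6,8-bis(3-methylbut-2-en-1-yl)-5,7-bis(triethylsilyloxy)-4H-chromen-4-one F4.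
- 12 is treated in the same two ways to give 4-bromo-2-(3-methylbut-2-en-1-yl)benzene-1,3-diol F5 and then 1-bromo-3-(3-methylbut-2-en-1-yl)-2,4-bis(triethylsilyloxy)benzene F6.
- F4 and F6 are coupled under the step 6 conditions, where the Et3SiCl in the medium keeps the phenols silylated, to triethyl{[(2S)-6,8-bis(3-methylbut-2-en-1-yl)-2-[3-(3-methylbut-2-en-1-yl)-2,4-bis(triethylsilyloxy)phenyl]-5,7-bis(triethylsilyloxy)-2H-chromen-4-yl]oxy}silane F7.
- F7 is not isolated but treated with Bu4NF/AcOH (THF, 0 °C), which removes all five silyl groups and gives 16.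

The flavanone then never meets strong acid or base, and any chroman by-product of the acid step arises on achiral material that can be separated.

**Step 1 (unselective double C-prenylation, about 30%).** The fallback sets out from 1 and comes back at 3; it replaces direct C-alkylation by two rounds of O-alkylation and aromatic Claisen rearrangement, which fix the regiochemistry.
- The most acidic 4-OH of 1 is alkylated with isobutyl 2-methylbut-3-en-2-yl carbonate (Pd(PPh3)4 5 mol %, THF, 0 °C to rt) to give 1-[2,6-dihydroxy-4-(2-methylbut-3-en-2-yloxy)phenyl]ethan-1-one F8.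
- Claisen rearrangement (Eu(fod)3 10 mol %, CHCl3, 60 °C) moves the group to the ortho carbon with allyl inversion and gives 1-[2,4,6-trihydroxy-3-(3-methylbut-2-en-1-yl)phenyl]ethan-1-one F9.
- The same O-alkylation of F9 gives 1-[2,6-dihydroxy-4-(2-methylbut-3-en-2-yloxy)-3-(3-methylbut-2-en-1-yl)phenyl]ethan-1-one F10.
- A second Claisen rearrangement can only end at the one free ortho carbon and gives 3.

## Further compounds

F1 | step 6 | [2,4-bis(methoxymethoxy)-3-(3-methylbut-2-en-1-yl)phenyl]lithium | [Li]c1ccc(OCOC)c(CC=C(C)C)c1OCOC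
F2 | step 6 | [2,4-bis(methoxymethoxy)-3-(3-methylbut-2-en-1-yl)phenyl]boronic acid | OB(O)c1ccc(OCOC)c(CC=C(C)C)c1OCOC
F3 | step 7 | 5,7-dihydroxy-6,8-bis(3-methylbut-2-en-1-yl)-4H-chromen-4-one | O=c1ccoc2c(CC=C(C)C)c(O)c(CC=C(C)C)c(O)c12
F4 | step 7 | 6,8-bis(3-methylbut-2-en-1-yl)-5,7-bis(triethylsilyloxy)-4H-chromen-4-one | O=c1ccoc2c(CC=C(C)C)c(O[Si](CC)(CC)CC)c(CC=C(C)C)c(O[Si](CC)(CC)CC)c12
F5 | step 7 | 4-bromo-2-(3-methylbut-2-en-1-yl)benzene-1,3-diol | CC(C)=CCc1c(O)ccc(Br)c1O
F6 | step 7 | 1-bromo-3-(3-methylbut-2-en-1-yl)-2,4-bis(triethylsilyloxy)benzene | CC(C)=CCc1c(O[Si](CC)(CC)CC)ccc(Br)c1O[Si](CC)(CC)CC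
F7 | step 7 | triethyl{[(2S)-6,8-bis(3-methylbut-2-en-1-yl)-2-[3-(3-methylbut-2-en-1-yl)-2,4-bis(triethylsilyloxy)phenyl]-5,7-bis(triethylsilyloxy)-2H-chromen-4-yl]oxy}silane | CC(C)=CCc1c(O[Si](CC)(CC)CC)ccc([C@@H]2C=C(O[Si](CC)(CC)CC)c3c(O[Si](CC)(CC)CC)c(CC=C(C)C)c(O[Si](CC)(CC)CC)c(CC=C(C)C)c3O2)c1O[Si](CC)(CC)CC
F8 | step 1 | 1-[2,6-dihydroxy-4-(2-methylbut-3-en-2-yloxy)phenyl]ethan-1-one | CC(=O)c1c(O)cc(OC(C)(C)C=C)cc1O
F9 | step 1 | 1-[2,4,6-trihydroxy-3-(3-methylbut-2-en-1-yl)phenyl]ethan-1-one | CC(=O)c1c(O)cc(O)c(CC=C(C)C)c1O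
F10 | step 1 | 1-[2,6-dihydroxy-4-(2-methylbut-3-en-2-yloxy)-3-(3-methylbut-2-en-1-yl)phenyl]ethan-1-one | CC(=O)c1c(O)cc(OC(C)(C)C=C)c(CC=C(C)C)c1O
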